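**Plan**

- Feature: the cyclopentene has oxygen on both ring carbons that flank the carbinol carbon bearing the tridecanoyl group, with the C=C opposite, and without the acetyl group it has a mirror plane (meso). This pattern is that of a trans-4-hydroxy-5-alkylcyclopent-2-enone, the rearrangement product of a 2-furylcarbinol (furan C5 → free-carbinol carbon, furan C4/C3 → ring alkene, furan C2 → acetoxy-bearing carbon, carbinol carbon → quaternary carbon).
- Cuts, in retrosynthetic order: one acetate ester (enzymatic mono-deacetylation of a meso diacetate); the side-chain C=O and the tertiary C–OH (back to an exocyclic alkene); the C–H of the acetoxy-bearing carbon (back to a ring ketone); then, in one operation, the ring C–C bond between the quaternary carbon and the free-carbinol carbon together with the ring C=C (Piancatelli rearrangement, whose σ framework for the C=C is already the furan C3–C4 bond); last the furan–carbinol C–C bond.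
- Forward: the C13 chain is joined to furan first, the carbocycle is made from the furan ring in one step, and the later steps only adjust oxidation levels on the ring and on the first side-chain carbon.
- Stereochemistry: the rearrangement gives the racemic trans ketol; hydride then adds anti to the silyloxy group (cis ring oxygens), and OsO4 adds anti to both acetoxy groups (tertiary OH trans to them). Both enantiomers of every intermediate merge in the meso diacetate, and a lipase that cleaves one enantiotopic acetate sets the absolute configuration.

Key step: step 2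

Remark: every intermediate from the furylcarbinol to the diol diacetate is racemic and is drawn as the enantiomer that maps directly onto the target; the geometry of the exocyclic alkene does not affect the final product.

**Route**

Step 1
Reactants: 1 furan; 2 tetradecanal
Product: 4 rac-1-(furan-2-yl)tetradecan-1-ol, via 2-furyllithium 3 (not isolated)
Conditions: n-BuLi, THF, 0 °C; then 2, −78 °C to rt; H2O
Reagents that add atoms: none
Why: α-Lithiation of furan and 1,2-addition of the aryllithium to an aliphatic aldehyde is routine organolithium chemistry; the new carbinol centre forms racemic and is erased in step 2.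

Step 2
Reactants: 4 rac-1-(furan-2-yl)tetradecan-1-ol
Product: 6 rac-(4R,5S)-4-hydroxy-5-tridecylcyclopent-2-en-1-one, via hydroxypentadienyl cation 5 (not isolated)
Conditions: ZnCl2, 1,4-dioxane/H2O, reflux
Reagents that add atoms: water, O
Why: Piancatelli rearrangement: ZnCl2-assisted ionisation of the furylic C–O bond gives a furfuryl cation, water adds at furan C5, the hemiacetal ring opens to the hydroxypentadienyl cation 5, and a thermally allowed conrotatory 4π electrocyclisation joins the former carbinol carbon to the former furan C5, while loss of a proton turns the former furan C3–C4 bond into the ring C=C and the furan oxygen into the ketone. The closest known reaction type is exactly this acid-mediated conversion of 2-furyl alkyl carbinols into trans-4-hydroxy-5-alkylcyclopent-2-enones, here applied to a long-chain member. The one ring that closes, the cyclopentenone, does so by 4π conrotatory electrocyclisation of a pentadienyl cation (Nazarov-type) and not by a polar exo or endo attack, and the furan ring is opened in the same cascade. The two new stereocentres C4 and C5 are set trans by conrotation of the cation with both terminal substituents outside, which is also the more stable arrangement; no absolute control is exerted or needed, because both enantiomers converge on a meso diacetate later in the route. The step needs water to attack at furan C5 (attack at the carbinol carbon only returns 4) and must stop before isomerisation to the 2-alkyl-4-hydroxy isomer, which the unsubstituted C5 position and the weakly acidic ZnCl2 medium should secure.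

Step 3
Reactants: 6 rac-(4R,5S)-4-hydroxy-5-tridecylcyclopent-2-en-1-one
Product: 7 rac-(4R,5S)-4-[(tert-butyldimethylsilyl)oxy]-5-tridecylcyclopent-2-en-1-one
Conditions: t-BuMe2SiCl, imidazole, DMF, 0 °C to rt
Reagents that add atoms: tert-butyldimethylsilyl chloride, CC(C)(C)[Si](C)(C)Cl
Why: Imidazole-mediated silylation of a secondary alcohol is mild enough not to isomerise or dehydrate the β-hydroxy enone, and no stereocentre is affected.

Step 4
Reactants: 7 rac-(4R,5S)-4-[(tert-butyldimethylsilyl)oxy]-5-tridecylcyclopent-2-en-1-one
Product: 11 rac-(4R,5E)-4-[(tert-butyldimethylsilyl)oxy]-5-tridecylidenecyclopent-2-en-1-one, via lithium enolate 8 (not isolated), via selenide 9 (not isolated), via selenoxide 10 (not isolated)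
Conditions: LiN(iPr)2, THF, −78 °C; PhSeBr; then 30% H2O2, pyridine, CH2Cl2, 0 °C to rt
Reagents that add atoms: none
Why: α′-Selenenylation of the kinetic cross-conjugated enolate followed by selenoxide syn-elimination dehydrogenates the ketone toward the side chain, because selenoxides eliminate away from an oxygen-bearing β-carbon and the alternative would be a cyclopentadienone; the C5 stereocentre is deleted and the alkene geometry is immaterial later.

Step 5
Reactants: 11 rac-(4R,5E)-4-[(tert-butyldimethylsilyl)oxy]-5-tridecylidenecyclopent-2-en-1-one
Product: 12 rac-(1S,4R,5Z)-4-[(tert-butyldimethylsilyl)oxy]-5-tridecylidenecyclopent-2-en-1-ol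
Conditions: NaBH4, CeCl3·7H2O, MeOH, −78 °C
Reagents that add atoms: none
Why: Luche reduction gives 1,2-reduction of the cross-conjugated dienone, and hydride adds to the face opposite the silyloxy group, so the new carbinol is cis to it, as is known for 4-silyloxycyclopent-2-enones.

Step 6
Reactants: 12 rac-(1S,4R,5Z)-4-[(tert-butyldimethylsilyl)oxy]-5-tridecylidenecyclopent-2-en-1-ol
Product: 13 rac-(1R,3S)-2-tridecylidenecyclopent-4-ene-1,3-diol
Conditions: Bu4NF, THF, 0 °C
Reagents that add atoms: none
Why: Fluoride-induced cleavage of the silyl ether under non-acidic conditions spares the doubly allylic alcohols, and no stereocentre is touched.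

Step 7
Reactants: 13 rac-(1R,3S)-2-tridecylidenecyclopent-4-ene-1,3-diol
Product: 14 rac-(1R,3S)-2-tridecylidenecyclopent-4-ene-1,3-diyl diacetate
Conditions: Ac2O, pyridine, 4-(dimethylamino)pyridine (cat.), CH2Cl2, 0 °C to rt
Reagents that add atoms: acetic anhydride, CC(=O)OC(C)=O
Why: Acylation of the two secondary alcohols by nucleophilic catalysis proceeds with retention of configuration.

Step 8
Reactants: 14 rac-(1R,3S)-2-tridecylidenecyclopent-4-ene-1,3-diyl diacetate
Product: 15 rac-(1R,3S)-2-hydroxy-2-(1-hydroxytridecyl)cyclopent-4-ene-1,3-diyl diacetate
Conditions: K2OsO4·2H2O (cat.), N-methylmorpholine N-oxide, acetone/H2O, 0 °C to rt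
Reagents that add atoms: N-methylmorpholine N-oxide, C[N+]1([O-])CCOCC1; water, O
Why: Catalytic osmylation (syn-dihydroxylation through OsO4) should take the more electron-rich trisubstituted exocyclic alkene before the cis-disubstituted ring alkene and add to the face opposite both allylic acetoxy groups, which sets the tertiary carbinol trans to both ring oxygens; the side-chain carbinol centre follows from syn addition and is removed in step 9.

Step 9
Reactants: 15 rac-(1R,3S)-2-hydroxy-2-(1-hydroxytridecyl)cyclopent-4-ene-1,3-diyl diacetate
Product: 16 (1R,2r,3S)-2-hydroxy-2-tridecanoylcyclopent-4-ene-1,3-diyl diacetate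
Conditions: 2-iodoxybenzoic acid, DMSO, rt
Reagents that add atoms: none
Why: Oxidation with this hypervalent iodine reagent converts the secondary alcohol of a 1,2-diol into the α-hydroxy ketone without glycol cleavage, the tertiary alcohol and the esters being inert; the product is meso.

Step 10
Reactants: 16 (1R,2r,3S)-2-hydroxy-2-tridecanoylcyclopent-4-ene-1,3-diyl diacetate
Product: 17 (1S,2S,5R)-2,5-dihydroxy-2-tridecanoylcyclopent-3-en-1-yl acetate
Conditions: immobilised Candida antarctica lipase B, phosphate buffer (pH 7)/t-BuOMe, 30 °C
Reagents that add atoms: none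
Why: Lipase-catalysed hydrolysis of one enantiotopic ester of a meso diacetate (enzymatic desymmetrisation, known for cis-cyclopent-4-ene-1,3-diyl diacetates) should, by the empirical size rule for lipases and secondary alcohols (large group the quaternary ring carbon, medium group the vinylic CH), cleave the acetate on the R-configured carbon and leave the one on the S-configured carbon, which fixes the absolute configuration of all three stereocentres in a near-neutral medium that avoids acetyl migration and retro-aldol cleavage.

**Compound list**

1 | furan | c1ccoc1 | starting material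
2 | tetradecanal | CCCCCCCCCCCCCC=O | starting material
3 | 2-furyllithium (formed in situ) | [Li]c1ccco1 | intermediate
4 | rac-1-(furan-2-yl)tetradecan-1-ol | CCCCCCCCCCCCCC(O)c1ccco1 | intermediate
5 | hydroxypentadienyl cation, O-protonated (2Z)-4-hydroxyoctadeca-2,4-dienal (formed in situ) | CCCCCCCCCCCCCC=C(O)/C=C\C=[OH+] | intermediate
6 | rac-(4R,5S)-4-hydroxy-5-tridecylcyclopent-2-en-1-one (trans) | CCCCCCCCCCCCC[C@H]1[C@H](O)C=CC1=O | intermediate
7 | rac-(4R,5S)-4-[(tert-butyldimethylsilyl)oxy]-5-tridecylcyclopent-2-en-1-one | CCCCCCCCCCCCC[C@H]1[C@H](O[Si](C)(C)C(C)(C)C)C=CC1=O | intermediate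
8 | rac-lithium 5-[(tert-butyldimethylsilyl)oxy]-2-tridecylcyclopenta-1,3-dien-1-olate, the lithium enolate of 7 (formed in situ) | [Li+].CCCCCCCCCCCCCC1=C([O-])C=C[C@H]1O[Si](C)(C)C(C)(C)C | intermediate
9 | rac-4-[(tert-butyldimethylsilyl)oxy]-5-(phenylselanyl)-5-tridecylcyclopent-2-en-1-one, selenium trans to the silyloxy group (formed in situ) | CCCCCCCCCCCCC[C@]1([Se]c2ccccc2)[C@H](O[Si](C)(C)C(C)(C)C)C=CC1=O | intermediate
10 | Se-oxide of 9, selenium configuration undefined (formed in situ) | CCCCCCCCCCCCC[C@]1([Se](=O)c2ccccc2)[C@H](O[Si](C)(C)C(C)(C)C)C=CC1=O | intermediate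
11 | rac-(4R,5E)-4-[(tert-butyldimethylsilyl)oxy]-5-tridecylidenecyclopent-2-en-1-one | CCCCCCCCCCCC/C=C1\[C@H](O[Si](C)(C)C(C)(C)C)C=CC1=O | intermediate
12 | rac-(1S,4R,5Z)-4-[(tert-butyldimethylsilyl)oxy]-5-tridecylidenecyclopent-2-en-1-ol (cis ring oxygens; alkene geometry as in 11, only the descriptor changes) | CCCCCCCCCCCC/C=C1\[C@H](O[Si](C)(C)C(C)(C)C)C=C[C@@H]1O | intermediate
13 | rac-(1R,3S)-2-tridecylidenecyclopent-4-ene-1,3-diol (cis diol; alkyl chain of the alkylidene group syn to C1) | CCCCCCCCCCCC/C=C1\[C@H](O)C=C[C@@H]1O | intermediate
14 | rac-(1R,3S)-2-tridecylidenecyclopent-4-ene-1,3-diyl diacetate (alkyl chain syn to C1) | CCCCCCCCCCCC/C=C1\[C@H](OC(C)=O)C=C[C@@H]1OC(C)=O | intermediate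
15 | rac-(1R,3S)-2-hydroxy-2-(1-hydroxytridecyl)cyclopent-4-ene-1,3-diyl diacetate (acetoxy groups cis; tertiary hydroxyl trans to both; side-chain carbinol from syn addition) | CCCCCCCCCCCC[C@H](O)[C@]1(O)[C@H](OC(C)=O)C=C[C@@H]1OC(C)=O | intermediate
16 | (1R,2r,3S)-2-hydroxy-2-tridecanoylcyclopent-4-ene-1,3-diyl diacetate (meso; acetoxy groups cis to each other and to the acyl group) | CCCCCCCCCCCCC(=O)[C@]1(O)[C@H](OC(C)=O)C=C[C@@H]1OC(C)=O | intermediate
17 | (1S,2S,5R)-2,5-dihydroxy-2-tridecanoylcyclopent-3-en-1-yl acetate | CCCCCCCCCCCCC(=O)[C@]1(O)[C@H](O)C=C[C@@H]1OC(C)=O | target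

**Summary**

Total step count: 10. Longest linear sequence: 10 steps (from 1 and 2 to 17).

**Steps most likely to fail**

Step 8. Osmylation may not discriminate well enough between the exocyclic and the ring alkene, so that the ring alkene or both are dihydroxylated, and an acetyl group may migrate to the new side-chain hydroxyl before the oxidation. The fallback sets out from dienone 11 and returns at meso diacetate 16. Osmylation of 11 (K2OsO4·2H2O cat., N-methylmorpholine N-oxide), where the ring alkene is deactivated as a cyclopentenone C=C and the silyloxy group shields one face, should give the silyl-protected diol ketone F1. 2-Iodoxybenzoic acid then gives the α-hydroxy β-diketone F2. NaBH4/CeCl3·7H2O reduces the conjugated ring ketone in preference to the hindered side-chain ketone, with hydride anti to the silyloxy and acyl groups, to give the ring alcohol F3. HF·pyridine removes the silyl group to give the meso triol F4, and Ac2O/pyridine acetylates its two secondary hydroxyls to give 16.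

Step 10. The lipase may bind the hindered diacetate poorly, may differentiate the two acetates incompletely or in the opposite sense, and acetyl migration between the cis oxygens would erode the enantiomeric purity. The fallback sets out from ketol 6 and returns at target 17, and it tells the two ring oxygens apart by protecting groups instead of by a late enzyme step. Acetylation of 6 gives the racemic acetate F5. Its lipase-catalysed hydrolysis, a kinetic resolution of a simple 4-acyloxycyclopentenone, should by the same size rule return (4R,5S)-6 as a single enantiomer while the other enantiomer stays esterified. Steps 3 to 5 then give 7, 11 and 12 as single enantiomers with the configurations drawn. The free hydroxyl of 12 is acetylated to the silyl ether acetate F6, osmylation anti to both ring oxygens gives the diol F7, 2-iodoxybenzoic acid gives the silyl-protected ketone F8, and HF·pyridine removes the silyl group to give 17.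

Step 4. The tertiary α′ hydrogen lies on the face shielded by the silyloxy group, so deprotonation may be slow or may occur at the γ carbon, and the enolate may lose silanolate. The fallback sets out from 7 and returns at 11. Soft enolisation with Me3SiOTf/Et3N gives the silyl dienol ether F9, and Pd(OAc)2 in MeCN (Saegusa–Ito oxidation) dehydrosilylates it by β-hydride elimination from the side-chain CH2 to give 11.

**Further compounds**

F1 | step 8 | rac-4-[(tert-butyldimethylsilyl)oxy]-5-hydroxy-5-(1-hydroxytridecyl)cyclopent-2-en-1-one (tertiary hydroxyl trans to the silyloxy group) | CCCCCCCCCCCC[C@H](O)[C@]1(O)[C@H](O[Si](C)(C)C(C)(C)C)C=CC1=O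
F2 | step 8 | rac-4-[(tert-butyldimethylsilyl)oxy]-5-hydroxy-5-tridecanoylcyclopent-2-en-1-one (tertiary hydroxyl trans to the silyloxy group) | CCCCCCCCCCCCC(=O)[C@]1(O)[C@H](O[Si](C)(C)C(C)(C)C)C=CC1=O
F3 | step 8 | rac-1-{5-[(tert-butyldimethylsilyl)oxy]-1,2-dihydroxycyclopent-3-en-1-yl}tridecan-1-one (ring oxygens at C2 and C5 cis to each other and to the acyl group) | CCCCCCCCCCCCC(=O)[C@]1(O)[C@H](O[Si](C)(C)C(C)(C)C)C=C[C@@H]1O
F4 | step 8 | meso-1-(1,2,5-trihydroxycyclopent-3-en-1-yl)tridecan-1-one (secondary hydroxyls cis to each other and to the acyl group) | CCCCCCCCCCCCC(=O)[C@]1(O)[C@H](O)C=C[C@@H]1O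
F5 | step 10 | rac-trans-4-oxo-5-tridecylcyclopent-2-en-1-yl acetate | CCCCCCCCCCCCC[C@H]1[C@H](OC(C)=O)C=CC1=O
F6 | step 10 | acetate of single-enantiomer 12, (1S,4R)-4-[(tert-butyldimethylsilyl)oxy]-5-tridecylidenecyclopent-2-en-1-yl acetate | CCCCCCCCCCCC/C=C1\[C@H](O[Si](C)(C)C(C)(C)C)C=C[C@@H]1OC(C)=O
F7 | step 10 | tert-butyldimethylsilyl ether (at the free secondary ring hydroxyl) of the analogue of 17 that has 1-hydroxytridecyl in place of tridecanoyl | CCCCCCCCCCCC[C@H](O)[C@]1(O)[C@H](O[Si](C)(C)C(C)(C)C)C=C[C@@H]1OC(C)=O
F8 | step 10 | tert-butyldimethylsilyl ether of 17 at its secondary hydroxyl | CCCCCCCCCCCCC(=O)[C@]1(O)[C@H](O[Si](C)(C)C(C)(C)C)C=C[C@@H]1OC(C)=O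
F9 | step 4 | rac-tert-butyldimethyl{[4-tridecyl-3-(trimethylsilyloxy)cyclopenta-2,4-dien-1-yl]oxy}silane, the trimethylsilyl dienol ether of 7 | CCCCCCCCCCCCCC1=C(O[Si](C)(C)C)C=C[C@H]1O[Si](C)(C)C(C)(C)C
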